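**Retrosynthetic overview**
1. Target 24 comes from epoxy alcohol 23 by O-acylation, and 23 comes from (E)-allylic alcohol 22 by Sharpless epoxidation. The oxirane is the last ring formed.
2. 22 comes from (7E)-enone 19 by CBS reduction and acetylation. The E-alkene is made inside the ten-membered ring by a selenoxide syn-elimination.
3. The ten-membered ring (14) comes from cyclohexanone 13 by a four-carbon radical ring expansion. The acyl carbon moves from C(CO2Me) to the side-chain carbon, and loss of Bu3Sn gives the enoate.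
4. 13 comes from enone ester 7, Bu3SnLi and iodide 11 (two steps from 2,3-dihydrofuran).
5. 7 comes from cyclohexenone, isopropenyl-BF3K (Rh catalysis sets C4) and dimethyl carbonate. Ring order: six-membered carbocycle, then ten-membered carbocycle, then oxirane.

Assumption: stereocentres that are erased later (C1 of 4–6, C1/C6 of 12–13, C7 of 14–18) are carried as mixtures and left undefined in the SMILES.

Ring numbering for 14–24: C1 = C(CO2Me), C2 = alkene CH, C4 = CH(isopropenyl), C6 = C=O or CH–O, C7 and C8 = later oxirane carbons.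

**Step 1**
Reactants: 1 cyclohex-2-en-1-one; 2 potassium trifluoro(prop-1-en-2-yl)borate
Product: 3 (3S)-3-(prop-1-en-2-yl)cyclohexan-1-one
Conditions: [Rh(cod)2]PF6 (3 mol %), (S)-BINAP, toluene/H2O 4:1, 105 °C
Reagents that add atoms: none
Why: Hayashi–Miyaura-type rhodium-catalysed asymmetric 1,4-addition of an alkenylboron reagent, in which the (S)-BINAP–Rh alkenyl species sets the (S) centre as it does for other aryl and alkenyl donors.

**Step 2**
Reactants: 3 (3S)-3-(prop-1-en-2-yl)cyclohexan-1-one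
Product: 4 methyl (4S)-2-oxo-4-(prop-1-en-2-yl)cyclohexane-1-carboxylate
Conditions: NaH (2.2 equiv), (MeO)2CO, THF, reflux; aq HCl work-up
Reagents that add atoms: dimethyl carbonate, COC(=O)OC
Why: Claisen-type C-acylation under thermodynamic control gives the enolised β-keto ester at the α-carbon remote from the C3 substituent, and the existing centre is untouched.

**Step 3**
Reactants: 4 methyl (4S)-2-oxo-4-(prop-1-en-2-yl)cyclohexane-1-carboxylate
Product: 7 methyl (4S)-6-oxo-4-(prop-1-en-2-yl)cyclohex-1-ene-1-carboxylate, via selenide 5 (not isolated), via selenoxide 6 (not isolated)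
Conditions: PhSeCl, pyridine, CH2Cl2, 0 °C; then 30 % H2O2, 0 °C to rt
Reagents that add atoms: none
Why: α-Selenenylation of the β-dicarbonyl enol followed by selenoxide syn-elimination can only eliminate toward the single β-CH2 and gives the 2-carbomethoxy enone.

**Step 4**
Reactants: 8 2,3-dihydrofuran
Product: 9 4,4-bis(phenylselanyl)butan-1-ol
Conditions: PhSeH (2.1 equiv), BF3·OEt2 (20 mol %), CH2Cl2, −20 °C to rt
Reagents that add atoms: benzeneselenol, [SeH]c1ccccc1
Why: Lewis-acid selenoacetalisation of the cyclic enol ether (a masked 4-hydroxybutanal) parallels the well-used bis(phenylthio) case.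

**Step 5**
Reactants: 9 4,4-bis(phenylselanyl)butan-1-ol
Product: 11 4-iodo-1,1-bis(phenylselanyl)butane, via mesylate 10 (not isolated)
Conditions: MsCl, Et3N, CH2Cl2, 0 °C; then NaI, acetone, rt
Reagents that add atoms: sodium iodide, [Na+].[I-]
Why: Mesylation followed by Finkelstein SN2 displacement avoids free iodine, which would complex the selenides.

**Step 6**
Reactants: 7 methyl (4S)-6-oxo-4-(prop-1-en-2-yl)cyclohex-1-ene-1-carboxylate; 11 4-iodo-1,1-bis(phenylselanyl)butane
Product: 13 methyl (4R)-1-[4,4-bis(phenylselanyl)butyl]-2-oxo-4-(prop-1-en-2-yl)-6-(tributylstannyl)cyclohexane-1-carboxylate, via stannyl enolate 12 (not isolated)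
Conditions: Bu3SnH, LiN(iPr)2, THF, −78 to 0 °C; 7, −78 °C; then 11, DMPU, −78 to 40 °C
Reagents that add atoms: tributylstannane (used as Bu3SnLi), CCCC[SnH](CCCC)CCCC
Why: Irreversible conjugate addition of the stannyl anion and C-alkylation of the resulting β-keto ester enolate make a three-component coupling whose two new centres are erased in step 7, and C4 keeps its geometry although its descriptor becomes R because tin changes the CIP ranking.

**Step 7**
Reactants: 13 methyl (4R)-1-[4,4-bis(phenylselanyl)butyl]-2-oxo-4-(prop-1-en-2-yl)-6-(tributylstannyl)cyclohexane-1-carboxylate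
Product: 14 methyl (1E,4S)-6-oxo-7-(phenylselanyl)-4-(prop-1-en-2-yl)cyclodec-1-ene-1-carboxylate
Conditions: (Bu3Sn)2 (10 mol %), hν (sunlamp), PhH (5 mM), 80 °C
Reagents that add atoms: none
Why: Proposed new method: a hydride-free, self-propagating four-carbon ring expansion in which Bu3Sn• abstracts one PhSe group, the α-seleno radical adds 6-exo to the ketone, the bicyclic alkoxy radical cleaves the C(O)–C(CO2Me) bond to a tertiary α-ester radical that is also β-stannyl-stabilised, and loss of Bu3Sn• forms the enoate and carries the chain, while reversible Bu3Sn• addition and elimination funnels the alkene to the more stable 1E isomer (cis ring path, ester trans to C3) and the surviving PhSe marks C7 regiospecifically; the closest known reaction types are the Dowd–Beckwith ring expansion and radical ring expansions terminated by β-stannyl scission.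

**Step 8**
Reactants: 14 methyl (1E,4S)-6-oxo-7-(phenylselanyl)-4-(prop-1-en-2-yl)cyclodec-1-ene-1-carboxylate
Product: 17 methyl (1E,4S)-6-oxo-7-(phenylselanyl)-4-(prop-1-en-2-yl)-7-{[(triethylsilyl)oxy]methyl}cyclodec-1-ene-1-carboxylate, via lithium enolate 15 (not isolated), via lithium alkoxide 16 (not isolated)
Conditions: LiN(SiMe3)2, THF, −78 to −40 °C; CH2O (gas), −78 °C; Et3SiCl, −78 to 0 °C
Reagents that add atoms: formaldehyde, C=O; chlorotriethylsilane, CC[Si](Cl)(CC)CC
Why: The selenium-acidified C7–H is removed selectively under equilibrating conditions, and a formaldehyde aldol with O-silylation gives the quaternary α-seleno ketone, which has no α-H left for β-elimination.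

**Step 9**
Reactants: 17 methyl (1E,4S)-6-oxo-7-(phenylselanyl)-4-(prop-1-en-2-yl)-7-{[(triethylsilyl)oxy]methyl}cyclodec-1-ene-1-carboxylate
Product: 19 methyl (1E,4S,7E)-6-oxo-4-(prop-1-en-2-yl)-7-{[(triethylsilyl)oxy]methyl}cyclodeca-1,7-diene-1-carboxylate, via selenoxide 18 (not isolated)
Conditions: 30 % H2O2, pyridine, CH2Cl2, 0 °C to rt
Reagents that add atoms: none
Why: In this selenoxide syn-elimination the syn-periplanar Se–C7–C8–H array of a ten-membered ring is reached with a ring torsion near 120° (leading to E) rather than 0° (leading to Z), as in amine-oxide eliminations of cyclodecyl systems, and elimination toward the oxygen-bearing CH2 is disfavoured.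

**Step 10**
Reactants: 19 methyl (1E,4S,7E)-6-oxo-4-(prop-1-en-2-yl)-7-{[(triethylsilyl)oxy]methyl}cyclodeca-1,7-diene-1-carboxylate
Product: 21 methyl (1E,4S,6S,7E)-6-acetoxy-4-(prop-1-en-2-yl)-7-{[(triethylsilyl)oxy]methyl}cyclodeca-1,7-diene-1-carboxylate, via allylic alcohol 20 (not isolated)
Conditions: (R)-Me-CBS (20 mol %), catecholborane, toluene, −78 °C; MeOH; then Ac2O, Et3N, DMAP, CH2Cl2, 0 °C
Reagents that add atoms: acetic anhydride, CC(=O)OC(C)=O
Why: Corey–Bakshi–Shibata 1,2-reduction treats the α-branched alkenyl arm as the large group and CH2 as the small one, so the (R)-catalyst gives the 6S carbinol under reagent control, catecholborane spares the alkenes, and the alcohol is acetylated in the same flask.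

**Step 11**
Reactants: 21 methyl (1E,4S,6S,7E)-6-acetoxy-4-(prop-1-en-2-yl)-7-{[(triethylsilyl)oxy]methyl}cyclodeca-1,7-diene-1-carboxylate
Product: 22 methyl (1E,4S,6S,7E)-6-acetoxy-7-(hydroxymethyl)-4-(prop-1-en-2-yl)cyclodeca-1,7-diene-1-carboxylate
Conditions: HF·pyridine, THF, 0 °C
Reagents that add atoms: none
Why: Mildly acidic fluoride desilylation of the primary silyl ether leaves the esters in place and avoids base-induced acetyl migration.

**Step 12**
Reactants: 22 methyl (1E,4S,6S,7E)-6-acetoxy-7-(hydroxymethyl)-4-(prop-1-en-2-yl)cyclodeca-1,7-diene-1-carboxylate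
Product: 23 methyl (1E,4S,6S,7S,8R)-6-acetoxy-7,8-epoxy-7-(hydroxymethyl)-4-(prop-1-en-2-yl)cyclodec-1-ene-1-carboxylate
Conditions: Ti(OiPr)4 (20 mol %), L-(+)-diisopropyl tartrate (24 mol %), t-BuOOH, 4 Å MS, CH2Cl2, −20 °C
Reagents that add atoms: tert-butyl hydroperoxide, CC(C)(C)OO
Why: Katsuki–Sharpless asymmetric epoxidation touches only the allylic-alcohol alkene (isopropenyl and enoate are inert), is stereospecific so the E-alkene gives the trans-fused oxirane, and with the L-(+)-tartrate gives the (2S,3R)-type face known for allylic alcohols whose C3 substituent is cis to CH2OH, which corresponds to 7S,8R.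

**Step 13**
Reactants: 23 methyl (1E,4S,6S,7S,8R)-6-acetoxy-7,8-epoxy-7-(hydroxymethyl)-4-(prop-1-en-2-yl)cyclodec-1-ene-1-carboxylate
Product: 24 methyl (1E,4S,6S,7S,8R)-6-acetoxy-7,8-epoxy-7-{[(2-methylpropanoyl)oxy]methyl}-4-(prop-1-en-2-yl)cyclodec-1-ene-1-carboxylate
Conditions: i-PrCOCl, pyridine, DMAP (cat.), CH2Cl2, 0 °C
Reagents that add atoms: 2-methylpropanoyl chloride, CC(C)C(=O)Cl
Why: Simple O-acylation of the only free (primary) hydroxyl changes no stereocentre.

**Compound list**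
1 | cyclohex-2-en-1-one | O=C1C=CCCC1 | starting material
2 | potassium trifluoro(prop-1-en-2-yl)borate | C=C(C)[B-](F)(F)F.[K+] | starting material
3 | (3S)-3-(prop-1-en-2-yl)cyclohexan-1-one | C=C(C)[C@H]1CCCC(=O)C1 | intermediate
4 | methyl (4S)-2-oxo-4-(prop-1-en-2-yl)cyclohexane-1-carboxylate | C=C(C)[C@H]1CCC(C(=O)OC)C(=O)C1 | intermediate
5 | methyl (4S)-2-oxo-1-(phenylselanyl)-4-(prop-1-en-2-yl)cyclohexane-1-carboxylate | C=C(C)[C@H]1CCC([Se]c2ccccc2)(C(=O)OC)C(=O)C1 | intermediate
6 | methyl (4S)-2-oxo-1-(phenylseleninyl)-4-(prop-1-en-2-yl)cyclohexane-1-carboxylate | C=C(C)[C@H]1CCC([Se](=O)c2ccccc2)(C(=O)OC)C(=O)C1 | intermediate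
7 | methyl (4S)-6-oxo-4-(prop-1-en-2-yl)cyclohex-1-ene-1-carboxylate | C=C(C)[C@H]1CC=C(C(=O)OC)C(=O)C1 | intermediate
8 | 2,3-dihydrofuran | C1=COCC1 | starting material
9 | 4,4-bis(phenylselanyl)butan-1-ol | OCCCC([Se]c1ccccc1)[Se]c1ccccc1 | intermediate
10 | 4,4-bis(phenylselanyl)butyl methanesulfonate | CS(=O)(=O)OCCCC([Se]c1ccccc1)[Se]c1ccccc1 | intermediate
11 | 4-iodo-1,1-bis(phenylselanyl)butane | ICCCC([Se]c1ccccc1)[Se]c1ccccc1 | intermediate
12 | lithium enolate of methyl (4R)-2-oxo-4-(prop-1-en-2-yl)-6-(tributylstannyl)cyclohexane-1-carboxylate | C=C(C)[C@H]1CC([Sn](CCCC)(CCCC)CCCC)C(C(=O)OC)=C([O-])C1.[Li+] | intermediate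
13 | methyl (4R)-1-[4,4-bis(phenylselanyl)butyl]-2-oxo-4-(prop-1-en-2-yl)-6-(tributylstannyl)cyclohexane-1-carboxylate | C=C(C)[C@H]1CC([Sn](CCCC)(CCCC)CCCC)C(CCCC([Se]c2ccccc2)[Se]c2ccccc2)(C(=O)OC)C(=O)C1 | intermediate
14 | methyl (1E,4S)-6-oxo-7-(phenylselanyl)-4-(prop-1-en-2-yl)cyclodec-1-ene-1-carboxylate | C=C(C)[C@H]1C/C=C(/C(=O)OC)CCCC([Se]c2ccccc2)C(=O)C1 | intermediate
15 | lithium C6–C7 enolate of 14 | C=C(C)[C@H]1C/C=C(/C(=O)OC)CCCC([Se]c2ccccc2)=C([O-])C1.[Li+] | intermediate
16 | lithium alkoxide of the 7-(hydroxymethyl) aldol of 14 | C=C(C)[C@H]1C/C=C(/C(=O)OC)CCCC(C[O-])([Se]c2ccccc2)C(=O)C1.[Li+] | intermediate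
17 | methyl (1E,4S)-6-oxo-7-(phenylselanyl)-4-(prop-1-en-2-yl)-7-{[(triethylsilyl)oxy]methyl}cyclodec-1-ene-1-carboxylate | C=C(C)[C@H]1C/C=C(/C(=O)OC)CCCC(CO[Si](CC)(CC)CC)([Se]c2ccccc2)C(=O)C1 | intermediate
18 | selenoxide of 17 | C=C(C)[C@H]1C/C=C(/C(=O)OC)CCCC(CO[Si](CC)(CC)CC)([Se](=O)c2ccccc2)C(=O)C1 | intermediate
19 | methyl (1E,4S,7E)-6-oxo-4-(prop-1-en-2-yl)-7-{[(triethylsilyl)oxy]methyl}cyclodeca-1,7-diene-1-carboxylate | C=C(C)[C@H]1C/C=C(/C(=O)OC)CC/C=C(\CO[Si](CC)(CC)CC)C(=O)C1 | intermediate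
20 | methyl (1E,4S,6S,7E)-6-hydroxy-4-(prop-1-en-2-yl)-7-{[(triethylsilyl)oxy]methyl}cyclodeca-1,7-diene-1-carboxylate | C=C(C)[C@H]1C/C=C(/C(=O)OC)CC/C=C(\CO[Si](CC)(CC)CC)[C@@H](O)C1 | intermediate
21 | methyl (1E,4S,6S,7E)-6-acetoxy-4-(prop-1-en-2-yl)-7-{[(triethylsilyl)oxy]methyl}cyclodeca-1,7-diene-1-carboxylate | C=C(C)[C@H]1C/C=C(/C(=O)OC)CC/C=C(\CO[Si](CC)(CC)CC)[C@@H](OC(C)=O)C1 | intermediate
22 | methyl (1E,4S,6S,7E)-6-acetoxy-7-(hydroxymethyl)-4-(prop-1-en-2-yl)cyclodeca-1,7-diene-1-carboxylate | C=C(C)[C@H]1C/C=C(/C(=O)OC)CC/C=C(\CO)[C@@H](OC(C)=O)C1 | intermediate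
23 | methyl (1E,4S,6S,7S,8R)-6-acetoxy-7,8-epoxy-7-(hydroxymethyl)-4-(prop-1-en-2-yl)cyclodec-1-ene-1-carboxylate | C=C(C)[C@H]1C/C=C(/C(=O)OC)CC[C@H]2O[C@]2(CO)[C@@H](OC(C)=O)C1 | intermediate
24 | methyl (1E,4S,6S,7S,8R)-6-acetoxy-7,8-epoxy-7-{[(2-methylpropanoyl)oxy]methyl}-4-(prop-1-en-2-yl)cyclodec-1-ene-1-carboxylate (CNP0372928.1) | C=C(C)[C@H]1C/C=C(/C(=O)OC)CC[C@H]2O[C@]2(COC(=O)C(C)C)[C@@H](OC(C)=O)C1 | target

**Total steps:** 13. **Longest linear sequence:** 11 (steps 1, 2, 3, 6, 7, 8, 9, 10, 11, 12, 13).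

**Steps most likely to fail**

Step 7 (the proposed new step). The stabilised α-seleno radical may add too slowly to the ketone, or the α-seleno ketone product may re-enter the radical chain.

The fallback uses known chemistry. It sets out from 7 and comes back at 14. Bu3SnLi is added to 7 and the enolate is trapped with excess 1,4-diiodobutane to give methyl (4R)-1-(4-iodobutyl)-2-oxo-4-(prop-1-en-2-yl)-6-(tributylstannyl)cyclohexane-1-carboxylate F1. The established primary-radical version of the stannyl-terminated four-carbon ring expansion (AIBN, catalytic Bu3SnH, PhH, reflux) then gives methyl (1E,4S)-6-oxo-4-(prop-1-en-2-yl)cyclodec-1-ene-1-carboxylate F2. Selenium is introduced afterwards by kinetic enolisation (LiN(iPr)2, −78 °C) and PhSeBr. The less hindered C7 enolate predominates and the C5 regioisomer is removed by chromatography, which delivers 14.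

Step 9. The elimination could give some of the 7Z-enone.

The fallback sets out from 17 and comes back at 19. The same oxidation is run and the unwanted methyl (1E,4S,7Z)-6-oxo-4-(prop-1-en-2-yl)-7-{[(triethylsilyl)oxy]methyl}cyclodeca-1,7-diene-1-carboxylate F3 is collected. It is converted photochemically (350 nm, −20 °C, n→π* excitation of the planar, better-absorbing Z-enone). The twisted, weakly absorbing E-enone 19 should accumulate in the photostationary mixture. It is separated and the remaining F3 is recycled.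

Step 12. The Z-type trisubstituted allylic alcohol in a medium ring may react slowly or with eroded face selectivity.

The fallback sets out from 19 and comes back at 23. Nucleophilic Weitz–Scheffer epoxidation of the enone (t-BuOOH, DBU, peripheral attack on the E-enone) gives methyl (1E,4S,7S,8R)-7,8-epoxy-6-oxo-4-(prop-1-en-2-yl)-7-{[(triethylsilyl)oxy]methyl}cyclodec-1-ene-1-carboxylate F4. CBS reduction with the (R)-catalyst gives methyl (1E,4S,6S,7R,8R)-7,8-epoxy-6-hydroxy-4-(prop-1-en-2-yl)-7-{[(triethylsilyl)oxy]methyl}cyclodec-1-ene-1-carboxylate F5. Acetylation with Ac2O gives methyl (1E,4S,6S,7S,8R)-6-acetoxy-7,8-epoxy-4-(prop-1-en-2-yl)-7-{[(triethylsilyl)oxy]methyl}cyclodec-1-ene-1-carboxylate F6. HF·pyridine then releases 23.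

**Further compounds**
F1 | step 7 | methyl (4R)-1-(4-iodobutyl)-2-oxo-4-(prop-1-en-2-yl)-6-(tributylstannyl)cyclohexane-1-carboxylate | C=C(C)[C@H]1CC([Sn](CCCC)(CCCC)CCCC)C(CCCCI)(C(=O)OC)C(=O)C1
F2 | step 7 | methyl (1E,4S)-6-oxo-4-(prop-1-en-2-yl)cyclodec-1-ene-1-carboxylate | C=C(C)[C@H]1C/C=C(/C(=O)OC)CCCCC(=O)C1
F3 | step 9 | methyl (1E,4S,7Z)-6-oxo-4-(prop-1-en-2-yl)-7-{[(triethylsilyl)oxy]methyl}cyclodeca-1,7-diene-1-carboxylate | C=C(C)[C@H]1C/C=C(/C(=O)OC)CC/C=C(/CO[Si](CC)(CC)CC)C(=O)C1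
F4 | step 12 | methyl (1E,4S,7S,8R)-7,8-epoxy-6-oxo-4-(prop-1-en-2-yl)-7-{[(triethylsilyl)oxy]methyl}cyclodec-1-ene-1-carboxylate | C=C(C)[C@H]1C/C=C(/C(=O)OC)CC[C@H]2O[C@]2(CO[Si](CC)(CC)CC)C(=O)C1
F5 | step 12 | methyl (1E,4S,6S,7R,8R)-7,8-epoxy-6-hydroxy-4-(prop-1-en-2-yl)-7-{[(triethylsilyl)oxy]methyl}cyclodec-1-ene-1-carboxylate | C=C(C)[C@H]1C/C=C(/C(=O)OC)CC[C@H]2O[C@]2(CO[Si](CC)(CC)CC)[C@@H](O)C1
F6 | step 12 | methyl (1E,4S,6S,7S,8R)-6-acetoxy-7,8-epoxy-4-(prop-1-en-2-yl)-7-{[(triethylsilyl)oxy]methyl}cyclodec-1-ene-1-carboxylate | C=C(C)[C@H]1C/C=C(/C(=O)OC)CC[C@H]2O[C@]2(CO[Si](CC)(CC)CC)[C@@H](OC(C)=O)C1
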